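The flavanone is disconnected at C3–C4 of the pyranone ring C. The C4 ketone, the C3 methylene and the C2–H methine next to O1 together are the retron of an alkene hydroacylation, so ring C is simply an isomer of an achiral 2-(1-arylvinyloxy)benzaldehyde. An enantioselective rhodium-catalysed intramolecular hydroacylation closes ring C, makes C3–C4 and sets the only stereocentre (C2, S) in one atom-economical operation. The precursor holds ring A (formyl group, two prenyl groups, silyl ether) linked through O1 to the α-carbon of the ring B styrene. It arises from an aryl benzoate by carbonyl methylenation followed by bromine–lithium exchange and formylation.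

Key step: step 7

Assumption: which enantiomer of the ligand delivers (2S) cannot be derived with certainty. The route is written with whichever enantiomer of DTBM-SEGPHOS proves to do so.

TBS = tert-butyldimethylsilyl; prenyl = 3-methylbut-2-en-1-yl.

Step 1
Reactants: 1 4-bromoresorcinol (4-bromobenzene-1,3-diol); 2 prenyl bromide (1-bromo-3-methylbut-2-ene, 2.2 equiv)
Product: 3 4-bromo-2,6-bis(3-methylbut-2-en-1-yl)benzene-1,3-diol
Conditions: KOH (2.2 equiv), H2O, 0 °C to rt
Reagents that add atoms: none
Why: Double C-prenylation of the ambident resorcinolate in water (hydrogen bonding to the oxygens favours carbon alkylation, SN2 at the primary allylic bromide) can only end at C2 and C6, because C4 is blocked by bromine and C5 is meta to both oxygens.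

Step 2
Reactants: 4 2,4-dihydroxybenzoic acid
Product: 5 tert-butyldimethylsilyl 2,4-bis(tert-butyldimethylsilyloxy)benzoate
Conditions: TBSCl (3.5 equiv), imidazole, DMF, rt
Reagents that add atoms: tert-butyldimethylsilyl chloride, CC(C)(C)[Si](C)(C)Cl
Why: Exhaustive imidazole-promoted silylation masks both ring B phenols for the later titanium, lithium and rhodium chemistry and turns the acid into a silyl ester that can be activated without free acid.

Step 3
Reactants: 5 silyl ester; 3 4-bromo-2,6-diprenylresorcinol
Product: 7 6-bromo-3-hydroxy-2,4-bis(3-methylbut-2-en-1-yl)phenyl 2,4-bis(tert-butyldimethylsilyloxy)benzoate, via acid chloride 6 (not isolated)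
Conditions: 5, (COCl)2, DMF (cat.), CH2Cl2, 0 °C to rt, evaporate; then 3, Et3N (1.05 equiv), CH2Cl2, −20 °C
Reagents that add atoms: oxalyl chloride, O=C(Cl)C(=O)Cl (chlorine of 6 only)
Why: The chloroiminium salt from (COCl)2 and DMF converts the silyl ester into the acid chloride under neutral conditions, and the amine-mediated O-acylation should take place at the hydroxyl next to bromine, which is the more acidic one and has only one prenyl neighbour, while the other hydroxyl sits between two prenyl groups.

Step 4
Reactants: 7 monoester phenol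
Product: 8 6-bromo-3-(tert-butyldimethylsilyloxy)-2,4-bis(3-methylbut-2-en-1-yl)phenyl 2,4-bis(tert-butyldimethylsilyloxy)benzoate
Conditions: TBSOTf, 2,6-lutidine, CH2Cl2, 0 °C
Reagents that add atoms: tert-butyldimethylsilyl triflate, CC(C)(C)[Si](C)(C)OS(=O)(=O)C(F)(F)F
Why: Silylation with the silyl triflate overcomes the hindrance of the phenol between two prenyl groups, and the non-nucleophilic base leaves the aryl ester and the alkenes untouched.

Step 5
Reactants: 8 aryl benzoate
Product: 9 aryl 1-arylvinyl ether, 1-bromo-4-(tert-butyldimethylsilyloxy)-2-{1-[2,4-bis(tert-butyldimethylsilyloxy)phenyl]vinyloxy}-3,5-bis(3-methylbut-2-en-1-yl)benzene (the ester C=O of 8 replaced by C=CH2)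
Conditions: Cp2TiMe2 (3 equiv), toluene, 70 °C, dark; filtration through basic alumina
Reagents that add atoms: Cp2TiMe2, C[Ti](C)(C1C=CC=C1)C1C=CC=C1
Why: Petasis methylenation, in which thermolysis of Cp2TiMe2 gives Cp2Ti=CH2 that adds [2+2] to the ester carbonyl and cycloreverts to the enol ether under non-acidic conditions, is established for aryl benzoates and is inert to aryl bromides, silyl ethers and trisubstituted alkenes.

Step 6
Reactants: 9 bromo enol ether
Product: 12 4-(tert-butyldimethylsilyloxy)-2-{1-[2,4-bis(tert-butyldimethylsilyloxy)phenyl]vinyloxy}-3,5-bis(3-methylbut-2-en-1-yl)benzaldehyde, via aryllithium 10 (not isolated), via lithium hemiaminalate 11 (not isolated)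
Conditions: n-BuLi (1.1 equiv), THF, −78 °C; DMF (3 equiv), −78 °C to 0 °C; aq. NH4Cl; Et3N-deactivated silica
Reagents that add atoms: N,N-dimethylformamide, CN(C)C=O; n-butyllithium, [Li]CCCC (lithium of 10 and 11 only)
Why: Bromine–lithium exchange at −78 °C outruns deprotonation, and formylation of the aryllithium with DMF (Bouveault aldehyde synthesis) releases the aldehyde only on the aqueous quench, so no cationic C4 species ever meets the nucleophilic enol ether.

Step 7
Reactants: 12 enol ether aldehyde
Product: 13 (2S)-7-(tert-butyldimethylsilyloxy)-2-[2,4-bis(tert-butyldimethylsilyloxy)phenyl]-6,8-bis(3-methylbut-2-en-1-yl)chroman-4-one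
Conditions: [Rh(cod)Cl]2 (2.5 mol %), DTBM-SEGPHOS (5.5 mol %, the enantiomer that furnishes the (2S) product), Na[B(C6H3-3,5-(CF3)2)4] (5 mol %), 1,4-dioxane, 80 °C
Reagents that add atoms: none
Why: Proposed new method: the cationic monovalent rhodium bisphosphine complex adds oxidatively into the formyl C–H bond of 12, the acyl hydride of trivalent rhodium binds the tethered enol ether, hydride migrates to the alkene carbon that bears O1 and ring B (future C2) to give a seven-membered acyl alkyl rhodacycle, and reductive elimination joins the terminal CH2 (C3) to the acyl carbon (C4). The closest known reaction type is the endo- and enantioselective rhodium/DTBM-SEGPHOS hydroacylation of ortho-(2-substituted allyl)benzaldehydes to 3-substituted 3,4-dihydronaphthalen-1(2H)-ones, of which 12 is the analogue with O1 in place of the benzylic CH2, whereas an aryl 1-arylvinyl ether has not been shown as the alkene partner. Ring C closes in a formal 6-endo-trig mode, with both alkene carbons ending up inside the pyranone. C2 is set in the hydride migration, where the axially chiral ligand decides which alkene face is bound to the metal. The step needs endo regioselectivity over closure to the 2-aryl-2-methylbenzofuran-3-one, which the 1,1-disubstitution secures because the other insertion would require a tertiary alkylrhodium, and it needs chemoselectivity, which is secured because both prenyl groups are trisubstituted and sit meta to the formyl group, out of reach of the metal. The reacting alkene has no allylic hydrogen, so the alkene isomerisation and ene pathways open to the all-carbon substrates do not exist here.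

Step 8
Reactants: 13 tris-silyl flavanone
Product: 14 (2S)-7-hydroxy-2-(2,4-dihydroxyphenyl)-6,8-bis(3-methylbut-2-en-1-yl)chroman-4-one, the target
Conditions: Et3N·3HF, THF, 0 °C to rt; work-up kept slightly acidic
Reagents that add atoms: none
Why: Fluoride-mediated desilylation with mildly acidic Et3N·3HF frees the three phenols without basic phenoxide conditions, which would open ring C to the chalcone (retro-oxa-Michael) and racemise C2, and the medium is not acidic enough to cyclise the prenyl groups onto the C7 hydroxyl.

Compound list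
1 | 4-bromoresorcinol | Oc1ccc(Br)c(O)c1 | starting material
2 | prenyl bromide | CC(C)=CCBr | starting material
3 | 4-bromo-2,6-bis(3-methylbut-2-en-1-yl)benzene-1,3-diol | CC(C)=CCc1cc(Br)c(O)c(CC=C(C)C)c1O | intermediate
4 | 2,4-dihydroxybenzoic acid | O=C(O)c1ccc(O)cc1O | starting material
5 | TBS 2,4-bis(TBS-oxy)benzoate | O=C(O[Si](C)(C)C(C)(C)C)c1ccc(O[Si](C)(C)C(C)(C)C)cc1O[Si](C)(C)C(C)(C)C | intermediate
6 | 2,4-bis(TBS-oxy)benzoyl chloride (not isolated) | O=C(Cl)c1ccc(O[Si](C)(C)C(C)(C)C)cc1O[Si](C)(C)C(C)(C)C | intermediate
7 | 6-bromo-3-hydroxy-2,4-diprenylphenyl 2,4-bis(TBS-oxy)benzoate | CC(C)=CCc1cc(Br)c(OC(=O)c2ccc(O[Si](C)(C)C(C)(C)C)cc2O[Si](C)(C)C(C)(C)C)c(CC=C(C)C)c1O | intermediate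
8 | 6-bromo-3-(TBS-oxy)-2,4-diprenylphenyl 2,4-bis(TBS-oxy)benzoate | CC(C)=CCc1cc(Br)c(OC(=O)c2ccc(O[Si](C)(C)C(C)(C)C)cc2O[Si](C)(C)C(C)(C)C)c(CC=C(C)C)c1O[Si](C)(C)C(C)(C)C | intermediate
9 | bromo aryl 1-arylvinyl ether | CC(C)=CCc1cc(Br)c(OC(=C)c2ccc(O[Si](C)(C)C(C)(C)C)cc2O[Si](C)(C)C(C)(C)C)c(CC=C(C)C)c1O[Si](C)(C)C(C)(C)C | intermediate
10 | aryllithium from 9 (not isolated) | CC(C)=CCc1cc([Li])c(OC(=C)c2ccc(O[Si](C)(C)C(C)(C)C)cc2O[Si](C)(C)C(C)(C)C)c(CC=C(C)C)c1O[Si](C)(C)C(C)(C)C | intermediate
11 | lithium hemiaminalate, adduct of 10 and DMF (not isolated) | CC(C)=CCc1cc(C(O[Li])N(C)C)c(OC(=C)c2ccc(O[Si](C)(C)C(C)(C)C)cc2O[Si](C)(C)C(C)(C)C)c(CC=C(C)C)c1O[Si](C)(C)C(C)(C)C | intermediate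
12 | 4-(TBS-oxy)-2-{1-[2,4-bis(TBS-oxy)phenyl]vinyloxy}-3,5-diprenylbenzaldehyde | CC(C)=CCc1cc(C=O)c(OC(=C)c2ccc(O[Si](C)(C)C(C)(C)C)cc2O[Si](C)(C)C(C)(C)C)c(CC=C(C)C)c1O[Si](C)(C)C(C)(C)C | intermediate
13 | (2S)-7-(TBS-oxy)-2-[2,4-bis(TBS-oxy)phenyl]-6,8-diprenylchroman-4-one | CC(C)=CCc1cc2c(c(CC=C(C)C)c1O[Si](C)(C)C(C)(C)C)O[C@H](c1ccc(O[Si](C)(C)C(C)(C)C)cc1O[Si](C)(C)C(C)(C)C)CC2=O | intermediate
14 | (2S)-7-hydroxy-2-(2,4-dihydroxyphenyl)-6,8-diprenylchroman-4-one | CC(C)=CCc1cc2c(c(CC=C(C)C)c1O)O[C@H](c1ccc(O)cc1O)CC2=O | target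

Total step count: 8. Longest linear sequence: 7 steps (1 → 3 → 7 → 8 → 9 → 12 → 13 → 14; the branch from 4 is equally long).

Steps most likely to fail

Step 7 (bears the label "Proposed new method:"). The acylrhodium hydride may decarbonylate. Insertion may take the opposite regiochemistry, the alkylrhodium intermediate may lose the β-aryloxy group, the prenyl groups may isomerise, or facial selectivity may be poor.
- The fallback sets out from 12 and comes back at 13, and it makes the same C3–C4 bond by known radical chemistry.
- A thiol-catalysed acyl radical cyclisation of the alkenal is run with catalytic tert-dodecanethiol and AIBN in toluene at 80 °C.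
- The thiyl radical abstracts the formyl hydrogen. The acyl radical attacks the unsubstituted CH2 terminus in the 6-endo mode to give the benzylic α-oxy radical, and the thiol returns hydrogen.
- This should give the racemic tris-silyl flavanone F1.
- Preparative HPLC on an amylose carbamate chiral stationary phase separates 13 from the (2R)-tris-silyl flavanone F2.

Step 1. O-alkylation may compete, C-alkylation may stay incomplete, or over-alkylation with dearomatisation may occur.
- The fallback sets out from 1 and comes back at 3, replacing phenolate alkylation by halogenation and cross-coupling.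
- Iodination with N-iodosuccinimide (2 equiv, MeCN, 0 °C) fills the only two activated positions and gives 4-bromo-2,6-diiodobenzene-1,3-diol F3.
- A double Stille coupling follows with tributyl(3-methylbut-2-en-1-yl)stannane, Pd(PPh3)4, DMF, 80 °C.
- Oxidative addition to zerovalent palladium selects the two C–I bonds over C–Br, which delivers 3.

Step 3. Discrimination between the two phenolic hydroxyls may be poor during acylation.
- The fallback sets out from 3 and comes back at 8, bypassing 7. It moves the differentiation to a desilylation governed by leaving-group ability.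
- Silylation of both phenols (TBSOTf, 2,6-lutidine, CH2Cl2) gives the bis(silyl ether) F4.
- Cs2CO3 in DMF/H2O at rt cleaves the silyl ether next to bromine, which is less hindered and releases the better phenoxide leaving group. This gives 6-bromo-3-(tert-butyldimethylsilyloxy)-2,4-diprenylphenol F5.
- F5 is acylated with 6 (made from 5 as in step 3) using Et3N and catalytic DMAP in CH2Cl2 to give 8.

Further compounds
F1 | step 7 | racemic 7-(TBS-oxy)-2-[2,4-bis(TBS-oxy)phenyl]-6,8-diprenylchroman-4-one | CC(C)=CCc1cc2c(c(CC=C(C)C)c1O[Si](C)(C)C(C)(C)C)OC(c1ccc(O[Si](C)(C)C(C)(C)C)cc1O[Si](C)(C)C(C)(C)C)CC2=O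
F2 | step 7 | (2R)-7-(TBS-oxy)-2-[2,4-bis(TBS-oxy)phenyl]-6,8-diprenylchroman-4-one | CC(C)=CCc1cc2c(c(CC=C(C)C)c1O[Si](C)(C)C(C)(C)C)O[C@@H](c1ccc(O[Si](C)(C)C(C)(C)C)cc1O[Si](C)(C)C(C)(C)C)CC2=O
F3 | step 1 | 4-bromo-2,6-diiodobenzene-1,3-diol | Oc1c(I)cc(Br)c(O)c1I
F4 | step 3 | 1-bromo-2,4-bis(TBS-oxy)-3,5-diprenylbenzene | CC(C)=CCc1cc(Br)c(O[Si](C)(C)C(C)(C)C)c(CC=C(C)C)c1O[Si](C)(C)C(C)(C)C
F5 | step 3 | 6-bromo-3-(TBS-oxy)-2,4-diprenylphenol | CC(C)=CCc1cc(Br)c(O)c(CC=C(C)C)c1O[Si](C)(C)C(C)(C)C
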